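(The runs come from a simulation with made-up constants; the scatter is artificial.)

Amounts first: the books here are kept on the starting material, so each entry is a percentage of what was charged. The flask and both earlier runs charge partner and both substrates in the same equivalents, and they differ in concentration and time.

| flask | starting material | partner | second substrate | third substrate | remark | time |
|---|---|---|---|---|---|---|
| dawn | 10 mM | 1.1 equiv | 1 equiv | 1 equiv | run made earlier |  |
| spring | 40 mM | 1.1 equiv | 1 equiv | 1 equiv | run made earlier |  |
| flask | 20 mM | 1.10 equiv | 1.00 equiv | 1.00 equiv |  | 40 h |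

| run | time / h | target / % |
|---|---|---|
| dawn | 1.50 | 5.8 |
| dawn | 5.00 | 12.5 |
| dawn | 10.0 | 14.1 |
| dawn | 15.0 | 15.0 |
| dawn | 20.0 | 14.1 |
| dawn | 25.0 | 13.3 |
| dawn | 30.0 | 12.2 |
| spring | 5.00 | 13.7 |
| spring | 10.0 | 9.7 |
| spring | 15.0 | 8.0 |
| spring | 20.0 | 5.9 |
| spring | 25.0 | 5.4 |
| spring | 30.0 | 4.3 |

(standard deviation of a reading: 0.5 percentage points)

- amount of target in percent of the starting material charged, at 4.0 h, 15 h and 40 h

- what was read earlier has a scatter of 0.5 percentage points, one standard deviation

If every step is bimolecular, then at equal equivalents a higher charge speeds each step in proportion, so a share of the charge should follow one number. In the flask at 40 h that number stands at 800 mM·h; it is the dose, charged [starting material] times elapsed time, a reduced time. The dawn run at 20.0 h and the spring run at 5.00 h share a dose of 200 mM·h and read 14.1 % and 13.7 %, apart by 0.4 percentage points with a scatter of 0.5 points on each reading, so the rule stands as far as this overlap tests it.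

Now the ledger of this flask. At 4.0 h the dose is 80.0 mM·h, which the dawn run passes at 8.00 h, between readings of 12.5 % and 14.1 %. A straight line there enters 13.5 % as target, leaving 86.5 % unread. At 15 h the dose is 300 mM·h, the dose of the dawn run at 30.0 h, so target is entered at 12.2 %. At 40 h the dose equals that of the spring run at 20.0 h, so the entry is 5.9 %, leaving 94.1 % unread. The dawn run reads 15.0 % at 15.0 h and less afterwards, 12.2 % at 30.0 h, so that run loses target as the dose grows, and the unread column must hold what it becomes.

The forecast, reasoning “if every step is bimolecular”, gives 13.6 %, 11.9 % and 6 %.

The flask gives 14.6 %, 11.9 % and 6.48 %, so the interpolated entry lies 1.1 points below the result, and the two entries taken from readings differ from it by 0.3 points and 0.58 points.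

    starting material + partner → target (k = 4.41 M⁻¹ h⁻¹)
    second substrate + partner → second product (k = 0.293 M⁻¹ h⁻¹)
    third substrate + partner → third product (k = 2.48 M⁻¹ h⁻¹)
    starting material + target → side product (k = 16.7 M⁻¹ h⁻¹)

The books of the flask close at 40.0 h: starting material 8.65 %, target 6.48 % and side product 84.9 %, each side product counted as two, sum to 100 %. At 20.0 h the flask stands at a dose of 400 mM·h, the dose of the spring run at 10.0 h, and holds 10.2 % target where that run read 9.7 %.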